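**Plan**
- **Cuts** (C1 = lactone C=O): the side chain at C16–C17 (Suzuki) and C15=C16 (cross-metathesis). Both C–O bonds of the 1,2-dioxane, O–C3 and O–C6, go in one stroke as loss of H2O2. Then C2=C3 with the lactone C1–O bond (Z-olefination and lactonisation), C4–C5 (enolate alkylation) and C6=C7 (Wittig).
- **Enabling feature:** in the dioxane ring O–O–C3–C4–C5–C6, C3 is β to the lactone carbonyl C1, so its C–O bond is an oxa-Michael bond to a butenolide. C6 is a fully substituted carbon three atoms away, so its C–O bond can come from anti opening of a C6–C7 oxirane. H2O2 can therefore be stapled between two electrophilic carbons.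
- **Forward order:** the chain C5–C16 is built and joined to a lactate unit at C4–C5. The butenolide ring is closed first and a temporary C6–C7 oxirane is added. The dioxane ring is closed last, the helper C7–OH is removed, and the triene is attached at the very end.
- **Stereochemistry:** C4 comes from (R)-lactic acid by self-regeneration of stereocentres. C6 comes from a reagent-controlled Shi epoxidation followed by inversion. C3 comes from the C4–C5–C6 tether (cis ring fusion). Triene geometry comes from E-selective metathesis, Takai olefination and stereoretentive coupling.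

Key step: step 10

Remark: plakortolide numbering is used throughout. C1 is the lactone C=O, C2 the CH2, C3 the CH–OO, C4 the C(CH3)–O(lactone), C5 the ring CH2, C6 the C(CH3)–OO, and C7–C22 the side chain. In intermediates that carry the terminal alkene its CH2 carbon is C16.

Step 1
Reactants: 1 dec-9-enal
Product: 2 ethyl (2E)-2-methyldodeca-2,11-dienoate
Conditions: Ph3P=C(CH3)CO2Et, CH2Cl2, rt
Reagents that add atoms: ethyl 2-(triphenylphosphoranylidene)propanoate, CCOC(=O)C(C)=P(c1ccccc1)(c1ccccc1)c1ccccc1
Why: Wittig olefination with a stabilised, α-branched ylide is reliably E-selective, so the trisubstituted C6=C7 alkene is laid down with C5 and C8 trans and the remote terminal alkene is untouched.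

Step 2
Reactants: 2 ethyl (2E)-2-methyldodeca-2,11-dienoate
Product: 3 (2E)-2-methyldodeca-2,11-dien-1-ol
Conditions: i-Bu2AlH (2.2 equiv), CH2Cl2, −78 °C
Reagents that add atoms: none
Why: i-Bu2AlH reduces the conjugated ester by 1,2-addition to the allylic alcohol without conjugate reduction or loss of alkene geometry.

Step 3
Reactants: 3 (2E)-2-methyldodeca-2,11-dien-1-ol
Product: 4 (2E)-1-bromo-2-methyldodeca-2,11-diene
Conditions: CBr4, PPh3, CH2Cl2, 0 °C
Reagents that add atoms: tetrabromomethane, BrC(Br)(Br)Br
Why: The Appel reaction converts the primary allylic alcohol into the bromide under neutral conditions by SN2 displacement of the oxyphosphonium ion, which keeps the E geometry and avoids allylic transposition.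

Step 4
Reactants: 5 (R)-lactic acid
Product: 6 (2R,5R)-2-tert-butyl-5-methyl-1,3-dioxolan-4-one
Conditions: pivalaldehyde, p-TsOH (cat.), pentane, reflux with water separator; crystallisation at −78 °C
Reagents that add atoms: pivalaldehyde, CC(C)(C)C=O
Why: Acid-catalysed acetalisation (first stage of self-regeneration of stereocentres) stores the lactate chirality in the new acetal centre, the cis isomer being thermodynamically preferred and purified by low-temperature crystallisation.

Step 5
Reactants: 6 (2R,5R)-2-tert-butyl-5-methyl-1,3-dioxolan-4-one; 4 (2E)-1-bromo-2-methyldodeca-2,11-diene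
Product: 8 (2R,5S)-2-tert-butyl-5-methyl-5-[(2E)-2-methyldodeca-2,11-dien-1-yl]-1,3-dioxolan-4-one, via lithium enolate 7 (not isolated)
Conditions: LiN(i-Pr)2, THF, −78 °C; then 4, −78 to −20 °C
Reagents that add atoms: none
Why: In the planar enolate the tert-butyl group shields one face, so the allylic bromide is attacked trans to it (diastereoselective enolate alkylation, self-regeneration of stereocentres) and the quaternary centre C4 forms with overall retention, which gives the S configuration.

Step 6
Reactants: 8 (2R,5S)-2-tert-butyl-5-methyl-5-[(2E)-2-methyldodeca-2,11-dien-1-yl]-1,3-dioxolan-4-one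
Product: 9 (2S,4E)-2,4-dimethyltetradeca-4,13-diene-1,2-diol
Conditions: LiAlH4, Et2O, 0 °C
Reagents that add atoms: none
Why: LiAlH4 reduces the acylal-type lactone to the primary alcohol and releases the tertiary hydroxyl (the freed pivalaldehyde is reduced as well) without touching the quaternary centre or the unactivated alkenes.

Step 7
Reactants: 9 (2S,4E)-2,4-dimethyltetradeca-4,13-diene-1,2-diol
Product: 10 (2S,4E)-2-hydroxy-2,4-dimethyltetradeca-4,13-dienal
Conditions: IBX (1.2 equiv), DMSO, rt
Reagents that add atoms: none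
Why: IBX oxidises the primary alcohol of a 1,2-diol to the α-hydroxy aldehyde without glycol cleavage, and the aldehyde cannot epimerise because C4 is quaternary.

Step 8
Reactants: 10 (2S,4E)-2-hydroxy-2,4-dimethyltetradeca-4,13-dienal
Product: 12 (5S)-5-methyl-5-[(2E)-2-methyldodeca-2,11-dien-1-yl]furan-2(5H)-one, via Z-hydroxy enoate 11 (not isolated)
Conditions: (CF3CH2O)2P(O)CH2CO2Me, KN(SiMe3)2, 18-crown-6, THF, −78 °C to rt; p-TsOH (cat.) on work-up
Reagents that add atoms: methyl bis(2,2,2-trifluoroethyl)phosphonoacetate, COC(=O)CP(=O)(OCC(F)(F)F)OCC(F)(F)F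
Why: The Still–Gennari variant of the Horner–Wadsworth–Emmons reaction gives the Z-enoate under kinetic control, in which the tertiary hydroxyl lies next to the ester and lactonises (5-exo-trig acyl substitution) to close the butenolide, the first ring of the skeleton.

Step 9
Reactants: 12 (5S)-5-methyl-5-[(2E)-2-methyldodeca-2,11-dien-1-yl]furan-2(5H)-one
Product: 13 (5S)-5-methyl-5-{[(2S,3S)-2-methyl-3-(non-8-en-1-yl)oxiran-2-yl]methyl}furan-2(5H)-one
Conditions: ent-Shi ketone (L-series, from L-sorbose, 30 mol %), KHSO5 (as Oxone), K2CO3, Bu4NHSO4 (cat.), aq. Na2B4O7 buffer, MeCN–CH2(OMe)2, 0 °C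
Reagents that add atoms: potassium peroxymonosulfate, [K+].[O-]S(=O)(=O)OO
Why: Shi asymmetric epoxidation (chiral dioxirane, spiro transition state) is reagent-controlled and works best on E-trisubstituted alkenes; the L-series ketone, mirror image of the D-fructose ketone that gives R,R-epoxides, should give the 6S,7S-oxirane, while the electron-poor butenolide and the monosubstituted alkene react far more slowly.

Step 10
Reactants: 13 (5S)-5-methyl-5-{[(2S,3S)-2-methyl-3-(non-8-en-1-yl)oxiran-2-yl]methyl}furan-2(5H)-one
Product: 15 (1S,4R,6S)-4-[(1S)-1-hydroxydec-9-en-1-yl]-4,6-dimethyl-2,3,7-trioxabicyclo[4.3.0]nonan-8-one, via hydroperoxide 14 (not isolated)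
Conditions: anhydrous H2O2 (ca. 3 M in Et2O, 10 equiv), H3PMo12O40 (3 mol %), Et2O, 0 °C to rt; water wash, solvent switch; Et2NH (20 mol %), CF3CH2OH, rt
Reagents that add atoms: hydrogen peroxide, OO
Why: The acidic heteropolyacid activates the oxirane and H2O2 attacks the tertiary carbon C6 anti to the departing oxygen (borderline SN2) to give the β-hydroxy hydroperoxide 14; after the excess H2O2 is washed out, Et2NH generates the peroxy anion, which adds to C3 of the butenolide, and the lactone enolate is protonated at C2. The closest known reaction types are the phosphomolybdic-acid-catalysed perhydrolysis of trisubstituted epoxides and the amine-catalysed intramolecular oxa-Michael addition of tertiary hydroperoxides to butenolides and enoates. The one ring closed is the 1,2-dioxane, by a 6-exo-trig oxa-Michael closure (O–C3) that follows the intermolecular O–C6 bond formation, the temporary oxirane being opened in the same operation. C6 is set by inversion of the 6S oxirane carbon, C3 by the C4–C5–C6 tether, which lets the peroxy anion reach only the butenolide face syn to C5 (cis ring fusion), and C7 keeps its oxirane configuration. The step needs attack at C6 rather than C7 (secured by the cation-stabilising tertiary centre), OOH rather than the C7–OH as Michael donor (lower pKa and alpha effect), and no intermolecular epoxidation of the butenolide (no free H2O2 when base is present); the terminal alkene is inert throughout.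

Step 11
Reactants: 15 (1S,4R,6S)-4-[(1S)-1-hydroxydec-9-en-1-yl]-4,6-dimethyl-2,3,7-trioxabicyclo[4.3.0]nonan-8-one
Product: 16 O-phenyl thionocarbonate of 15 at the C7 oxygen (1S,4R,6S core, 1S side-chain carbinol)
Conditions: PhOC(S)Cl, pyridine, DMAP (cat.), CH2Cl2, 0 °C to rt
Reagents that add atoms: O-phenyl chlorothionoformate, ClC(=S)Oc1ccccc1
Why: Acylation of the only free hydroxyl with the reactive chlorothionoformate under nucleophilic catalysis installs the radical leaving group under mildly basic conditions in which any retro-oxa-Michael opening is reversible and returns the same cis-fused product.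

Step 12
Reactants: 16 O-phenyl thionocarbonate of 15
Product: 17 (1S,4S,6S)-4-(dec-9-en-1-yl)-4,6-dimethyl-2,3,7-trioxabicyclo[4.3.0]nonan-8-one
Conditions: Bu3SnH (5 equiv, 0.5 M), Et3B (20 mol %), air, toluene, 0 °C to rt
Reagents that add atoms: none
Why: In this Barton–McCombie deoxygenation the stannyl radical adds to C=S, the C7–O bond fragments and the secondary C7 radical is quenched by concentrated Bu3SnH at low temperature before it can attack the adjacent O–O bond (tin hydride reductions are tolerated by this class of peroxylactone), so the helper oxygen is removed and no stereocentre is touched.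

Step 13
Reactants: 17 (1S,4S,6S)-4-(dec-9-en-1-yl)-4,6-dimethyl-2,3,7-trioxabicyclo[4.3.0]nonan-8-one
Product: 18 (1S,4S,6S)-4,6-dimethyl-4-[(9E)-10-(4,4,5,5-tetramethyl-1,3,2-dioxaborolan-2-yl)dec-9-en-1-yl]-2,3,7-trioxabicyclo[4.3.0]nonan-8-one
Conditions: vinylboronic acid pinacol ester (3 equiv), second-generation Hoveyda–Grubbs catalyst (5 mol %), CH2Cl2, 40 °C
Reagents that add atoms: vinylboronic acid pinacol ester, C=CB1OC(C)(C)C(C)(C)O1
Why: Olefin cross-metathesis of a terminal alkene with the slowly homodimerising vinylboronate is selective for the cross product and gives the E-alkenylboronate, and hindered dialkyl peroxides and lactones are compatible with ruthenium alkylidenes.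

Step 14
Reactants: 19 (E)-pent-2-enal
Product: 20 (1E,3E)-1-iodohexa-1,3-diene
Conditions: CHI3, CrCl2 (6 equiv), THF, 0 °C, dark
Reagents that add atoms: iodoform, IC(I)I
Why: Takai olefination with the gem-dichromium reagent made from CHI3 converts the enal into the E-vinyl iodide with retention of the existing E-alkene.

Step 15
Reactants: 18 E-alkenylboronate; 20 (1E,3E)-1-iodohexa-1,3-diene
Product: 21 (1S,4S,6S)-4-[(9E,11E,13E)-hexadeca-9,11,13-trien-1-yl]-4,6-dimethyl-2,3,7-trioxabicyclo[4.3.0]nonan-8-one (target)
Conditions: PdCl2(dppf) (5 mol %), aq. K3PO4, THF, rt, degassed, dark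
Reagents that add atoms: none
Why: Suzuki–Miyaura sp2–sp2 coupling proceeds with retention of both alkene geometries, so the all-E triene is assembled at room temperature under mild base after all oxidising and radical conditions, and palladium-catalysed couplings are tolerated by 1,2-dioxanes.

**Compound list**
1 | dec-9-enal | C=CCCCCCCCC=O | starting material
2 | ethyl (2E)-2-methyldodeca-2,11-dienoate | C=CCCCCCCC/C=C(\C)C(=O)OCC | intermediate
3 | (2E)-2-methyldodeca-2,11-dien-1-ol | C=CCCCCCCC/C=C(\C)CO | intermediate
4 | (2E)-1-bromo-2-methyldodeca-2,11-diene | C=CCCCCCCC/C=C(\C)CBr | intermediate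
5 | (R)-lactic acid | C[C@@H](O)C(=O)O | starting material
6 | (2R,5R)-2-tert-butyl-5-methyl-1,3-dioxolan-4-one | C[C@H]1O[C@@H](C(C)(C)C)OC1=O | intermediate
7 | lithium enolate of 6 (not isolated) | CC1=C([O-])O[C@H](C(C)(C)C)O1.[Li+] | intermediate
8 | (2R,5S)-2-tert-butyl-5-methyl-5-[(2E)-2-methyldodeca-2,11-dien-1-yl]-1,3-dioxolan-4-one | C=CCCCCCCC/C=C(\C)C[C@]1(C)O[C@@H](C(C)(C)C)OC1=O | intermediate
9 | (2S,4E)-2,4-dimethyltetradeca-4,13-diene-1,2-diol | C=CCCCCCCC/C=C(\C)C[C@](C)(O)CO | intermediate
10 | (2S,4E)-2-hydroxy-2,4-dimethyltetradeca-4,13-dienal | C=CCCCCCCC/C=C(\C)C[C@](C)(O)C=O | intermediate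
11 | methyl (2Z,4S,6E)-4-hydroxy-4,6-dimethylhexadeca-2,6,15-trienoate (not isolated) | C=CCCCCCCC/C=C(\C)C[C@](C)(O)/C=C\C(=O)OC | intermediate
12 | (5S)-5-methyl-5-[(2E)-2-methyldodeca-2,11-dien-1-yl]furan-2(5H)-one | C=CCCCCCCC/C=C(\C)C[C@]1(C)OC(=O)C=C1 | intermediate
13 | (5S)-5-methyl-5-{[(2S,3S)-2-methyl-3-(non-8-en-1-yl)oxiran-2-yl]methyl}furan-2(5H)-one | C=CCCCCCCC[C@@H]1O[C@@]1(C)C[C@]2(C)OC(=O)C=C2 | intermediate
14 | (5S)-5-[(2R,3S)-2-hydroperoxy-3-hydroxy-2-methyldodec-11-en-1-yl]-5-methylfuran-2(5H)-one (not isolated) | C=CCCCCCCC[C@H](O)[C@@](OO)(C)C[C@]1(C)OC(=O)C=C1 | intermediate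
15 | (1S,4R,6S)-4-[(1S)-1-hydroxydec-9-en-1-yl]-4,6-dimethyl-2,3,7-trioxabicyclo[4.3.0]nonan-8-one | C=CCCCCCCC[C@H](O)[C@@]1(C)C[C@]2(C)OC(=O)C[C@@H]2OO1 | intermediate
16 | O-phenyl thionocarbonate of 15 at the C7 oxygen | C=CCCCCCCC[C@H](OC(=S)Oc3ccccc3)[C@@]1(C)C[C@]2(C)OC(=O)C[C@@H]2OO1 | intermediate
17 | (1S,4S,6S)-4-(dec-9-en-1-yl)-4,6-dimethyl-2,3,7-trioxabicyclo[4.3.0]nonan-8-one | C=CCCCCCCCC[C@@]1(C)C[C@]2(C)OC(=O)C[C@@H]2OO1 | intermediate
18 | (1S,4S,6S)-4,6-dimethyl-4-[(9E)-10-(4,4,5,5-tetramethyl-1,3,2-dioxaborolan-2-yl)dec-9-en-1-yl]-2,3,7-trioxabicyclo[4.3.0]nonan-8-one | CC1(C)OB(/C=C/CCCCCCCC[C@@]2(C)C[C@]3(C)OC(=O)C[C@@H]3OO2)OC1(C)C | intermediate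
19 | (E)-pent-2-enal | CC/C=C/C=O | starting material
20 | (1E,3E)-1-iodohexa-1,3-diene | CC/C=C/C=C/I | intermediate
21 | (1S,4S,6S)-4-[(9E,11E,13E)-hexadeca-9,11,13-trien-1-yl]-4,6-dimethyl-2,3,7-trioxabicyclo[4.3.0]nonan-8-one | CC/C=C/C=C/C=C/CCCCCCCC[C@@]1(C)C[C@]2(C)OC(=O)C[C@@H]2OO1 | target

**Step count**
Total step count: 15. Longest linear sequence: 13 steps (steps 1–3, 5–13 and 15).

**Steps most likely to fail**

**Step 10.** The tertiary C6–O bond may ionise ahead of attack. That would erode stereochemical fidelity at C6 or cause a hydride shift to a C7 ketone. Alternatively the β-hydroxy hydroperoxide may fragment across C6–C7 under base before the ring closes. The fallback gives up control at C6 and avoids both the oxirane and the β-hydroxy group. It sets out from 12. Bromohydroperoxidation with 1,3-dibromo-5,5-dimethylhydantoin and anhydrous H2O2 in Et2O at −40 °C adds Br to C7 and OOH to C6, anti and Markovnikov, on the electron-rich trisubstituted alkene only. This gives (5S)-5-[(2R,3S)-3-bromo-2-hydroperoxy-2-methyldodec-11-en-1-yl]-5-methylfuran-2(5H)-one F1 together with its 6S,7R diastereomer. Et2NH in CF3CH2OH then closes the dioxane to (1S,4R,6S)-4-[(1S)-1-bromodec-9-en-1-yl]-4,6-dimethyl-2,3,7-trioxabicyclo[4.3.0]nonan-8-one F2. Bu3SnH with Et3B removes the bromine, and chromatography separates the C6 epimers. The fallback comes back to the route at 17.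

**Step 12.** The C7 radical may attack the neighbouring O–O bond, closing an oxirane and releasing an alkoxyl radical, faster than it takes up hydrogen. The fallback never places a radical next to the peroxide, again at the price of control at C6. It sets out from 12. Markovnikov hydrobromination of the trisubstituted alkene (HBr, CH2Cl2, −78 °C) gives (5S)-5-(2-bromo-2-methyldodec-11-en-1-yl)-5-methylfuran-2(5H)-one F3. Silver-assisted perhydrolysis of the tertiary bromide (AgOCOCF3, anhydrous H2O2, Et2O, 0 °C) then gives (5S)-5-[(2S)-2-hydroperoxy-2-methyldodec-11-en-1-yl]-5-methylfuran-2(5H)-one F4 and its C6 epimer. Et2NH in CF3CH2OH closes the dioxane, and chromatography separates the epimers. The fallback comes back to the route at 17 and bypasses steps 9–12.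

**Step 13.** The ruthenium alkylidene may be consumed by the O–O bond. The metathesis may also stall at the homodimer or give poor control of alkene geometry. The fallback replaces metathesis by cleavage and olefination. It sets out from 17. Ozonolysis (O3, CH2Cl2, −78 °C, then Me2S) gives 9-[(1S,4S,6S)-4,6-dimethyl-8-oxo-2,3,7-trioxabicyclo[4.3.0]nonan-4-yl]nonanal F5. The E-selective boron-Wittig reaction with CH2(Bpin)2 and lithium 2,2,6,6-tetramethylpiperidide (THF, −78 °C) then converts the aldehyde into the alkenylboronate. The fallback comes back to the route at 18.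

**Further compounds**
F1 | step 10 | (5S)-5-[(2R,3S)-3-bromo-2-hydroperoxy-2-methyldodec-11-en-1-yl]-5-methylfuran-2(5H)-one | C=CCCCCCCC[C@H](Br)[C@@](OO)(C)C[C@]1(C)OC(=O)C=C1
F2 | step 10 | (1S,4R,6S)-4-[(1S)-1-bromodec-9-en-1-yl]-4,6-dimethyl-2,3,7-trioxabicyclo[4.3.0]nonan-8-one | C=CCCCCCCC[C@H](Br)[C@@]1(C)C[C@]2(C)OC(=O)C[C@@H]2OO1
F3 | step 12 | (5S)-5-(2-bromo-2-methyldodec-11-en-1-yl)-5-methylfuran-2(5H)-one (both C6 epimers) | C=CCCCCCCCCC(C)(Br)C[C@]1(C)OC(=O)C=C1
F4 | step 12 | (5S)-5-[(2S)-2-hydroperoxy-2-methyldodec-11-en-1-yl]-5-methylfuran-2(5H)-one | C=CCCCCCCCC[C@@](OO)(C)C[C@]1(C)OC(=O)C=C1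
F5 | step 13 | 9-[(1S,4S,6S)-4,6-dimethyl-8-oxo-2,3,7-trioxabicyclo[4.3.0]nonan-4-yl]nonanal | O=CCCCCCCCC[C@@]1(C)C[C@]2(C)OC(=O)C[C@@H]2OO1
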